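**Retrosynthetic overview**

1. Numbering: ring O1, C2 (pentyl), C3 (OH), C4, C5; side chain C1′ (O‑palmitoyl) to C10′. The ester and the free C3–OH come last (palmitoylation, MOM removal); the C1′–C2′ bond comes from chelation‑controlled addition of non‑8‑enylmagnesium bromide to the 2,5‑trans oxolane‑2‑carbaldehyde 14.
2. Key disconnection: oxolane 14 ⇐ six‑membered cyclic enol ether 12 (ring O1, C2, C3, C4, C5=C1′) by oxidative ring contraction; O1 shifts from C1′ to C5 and C1′ leaves the ring as the formyl carbon.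
3. Enabling feature: C5 carries both the ring oxygen O1 and an exocyclic oxygenated carbon C1′ (the O1–C5–C1′–O array left by a 1,2‑oxygen shift), and the C2 pentyl and C3 oxygen sit cis on one ring face, so an electrophile enters C5 from the other face and the inversion delivers the 2,5‑trans ring.
4. 12 ⇐ lactol 10 (dehydration) ⇐ linear hydroformylation of syn alkoxy alcohol 8 ⇐ Brown (Z)‑γ‑alkoxyallylboration of hexanal, which sets C2 and C3; C5 and C1′ are then relayed by substrate control.
5. Ring order: oxane first (step 3), contracted to the oxolane in step 5; no other ring is made.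

Key step: step 5

Assumption: (+)‑Ipc2BOMe is the antipode made from (−)‑α‑pinene, whose allyl and γ‑alkoxyallyl boranes attack the Re face of unbranched aliphatic aldehydes; compounds 1, 2, 4, 5, 15 and 17 are taken as commercial.

**Route**

Step 1
Reactants: 1 prop‑2‑en‑1‑ol; 2 chloromethyl methyl ether
Product: 3 3‑(methoxymethoxy)prop‑1‑ene
Conditions: i‑Pr2NEt, CH2Cl2, 0 °C → rt
Reagents that add atoms: chloromethyl methyl ether 2 (COCCl)
Why: MOM protection, i.e. O‑alkylation of the primary alcohol by the α‑chloro ether with an amine as acid scavenger, is routine and creates no stereocentre.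

Step 2
Reactants: 3 3‑(methoxymethoxy)prop‑1‑ene; 4 (+)‑B‑methoxydiisopinocampheylborane; 5 hexanal
Product: 8 (3S,4S)‑3‑(methoxymethoxy)non‑1‑en‑4‑ol, via (Z)‑alkoxyallylborane 6 (not isolated), via borinate 7 (not isolated)
Conditions: s‑BuLi, THF, −78 °C; 4; BF3·OEt2; 5, −78 °C → rt; NaOH, H2O2
Reagents that add atoms: hexanal 5 (CCCCCC=O)
Why: Brown (Z)‑γ‑alkoxyallylboration: kinetic deprotonation gives the chelated (Z)‑alkoxyallyl anion, boron takes it up, and addition to 5 through a closed chair (Zimmerman–Traxler) transition state turns the Z geometry into the syn (threo) relationship while the isopinocampheyl groups of 4 select the Re face of the aldehyde, so that C3 and C4 should both be S.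

Step 3
Reactants: 8 (3S,4S)‑3‑(methoxymethoxy)non‑1‑en‑4‑ol
Product: 10 (5S,6S)‑5‑(methoxymethoxy)‑6‑pentyloxan‑2‑ol (anomer mixture), via hydroxy aldehyde 9 (not isolated)
Conditions: Rh(acac)(CO)2 (cat.), BIPHEPHOS (cat.), CO/H2 (1:1, 5 bar), THF, 60 °C
Reagents that add atoms: carbon monoxide ([C-]#[O+])
Why: Linear‑selective rhodium/bisphosphite hydroformylation of the monosubstituted alkene (branched insertion is disfavoured next to the alkoxy‑bearing carbon) gives δ‑hydroxy aldehyde 9, which closes spontaneously to the six‑membered lactol, the two stereocentres being untouched and the anomeric centre being removed in the next step.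

Step 4
Reactants: 10 (5S,6S)‑5‑(methoxymethoxy)‑6‑pentyloxan‑2‑ol
Product: 12 (2S,3S)‑3‑(methoxymethoxy)‑2‑pentyl‑3,4‑dihydro‑2H‑pyran, via anomeric mesylate 11 (not isolated)
Conditions: MsCl, Et3N, CH2Cl2, −20 °C → reflux
Reagents that add atoms: none
Why: Mesylation of the anomeric hydroxyl and amine‑induced elimination through the oxocarbenium ion is the standard conversion of a 2‑deoxy lactol into a glycal (cyclic enol ether) and involves no stereocentre.

Step 5
Reactants: 12 (2S,3S)‑3‑(methoxymethoxy)‑2‑pentyl‑3,4‑dihydro‑2H‑pyran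
Product: 14 (2R,4S,5S)‑4‑(methoxymethoxy)‑5‑pentyloxolane‑2‑carbaldehyde, via organothallium hemiacetal 13 (not isolated)
Conditions: Tl(NO3)3·3H2O, MeCN, 0 °C → rt; aq. NaHCO3; used crude
Reagents that add atoms: water, from the hydrate (O)
Why: Electrophilic oxythallation of the enol ether (numbering of 12) puts Tl(III) on C5 and water on C6 to give hemiacetal 13; in the chair that keeps the pentyl group equatorial the C5–Tl bond is equatorial and antiperiplanar to the ring O1–C6 bond, so O1 shifts from C6 to C5 with loss of thallium(I) nitrate and inversion at C5, and the protonated aldehyde so formed loses H+ to give 14 (the open hydroxy aldehyde form of 13 closing by displacement of thallium would give the same product). The closest known reaction type is the thallium(III) nitrate ring contraction of glycals to 2,5‑anhydroaldoses, a relative of the deaminative and 2‑O‑triflate ring contractions of pyranosides. The oxolane closes by a 1,2‑shift of ring oxygen through a three‑centre transition state (3‑exo‑tet in character), equivalent in outcome to a 5‑exo‑tet SN2 closure of O1 on C5. The new stereocentre (target C5) is under substrate control: the electrophile should add to the face opposite to the cis‑disposed C2 pentyl and axial C3 MOM‑oxy groups (attack on their face would be 1,3‑diaxial to the MOM‑oxy group), and the stereospecific inversion turns this into the 2,5‑trans ring. The step needs facial selectivity in the addition and migration of ring oxygen in preference to a hydride or carbon shift; the first is secured by both substituents lying on one face, the second by the antiperiplanar O1–C6 bond and by the oxocarbenium ion that only the oxygen shift produces.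

Step 6
Reactants: 14 (2R,4S,5S)‑4‑(methoxymethoxy)‑5‑pentyloxolane‑2‑carbaldehyde; 15 9‑bromonon‑1‑ene
Product: 16 (1R)‑1‑[(2R,4S,5S)‑4‑(methoxymethoxy)‑5‑pentyloxolan‑2‑yl]dec‑9‑en‑1‑ol
Conditions: 15, Mg, Et2O; 14, MgBr2·OEt2, CH2Cl2, −78 °C; then aq. NH4Cl
Reagents that add atoms: non‑8‑enylmagnesium bromide, from 15 and Mg (C=CCCCCCCC[Mg]Br)
Why: Cram‑chelate (chelation‑controlled) Grignard addition: Mg(II) bridges the carbonyl oxygen and the ring oxygen, and the nucleophile attacks the carbonyl face flanked by the ring C–H, which should give the threo (1R) carbinol.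

Step 7
Reactants: 16 (1R)‑1‑[(2R,4S,5S)‑4‑(methoxymethoxy)‑5‑pentyloxolan‑2‑yl]dec‑9‑en‑1‑ol; 17 hexadecanoyl chloride
Product: 18 (1R)‑1‑[(2R,4S,5S)‑4‑(methoxymethoxy)‑5‑pentyloxolan‑2‑yl]dec‑9‑en‑1‑yl hexadecanoate
Conditions: pyridine, DMAP (cat.), CH2Cl2, 0 °C → rt
Reagents that add atoms: hexadecanoyl chloride 17 (CCCCCCCCCCCCCCCC(=O)Cl)
Why: DMAP‑catalysed acylation (nucleophilic catalysis) of the only free hydroxyl by the acid chloride proceeds with retention at the carbinol carbon.

Step 8
Reactants: 18 (1R)‑1‑[(2R,4S,5S)‑4‑(methoxymethoxy)‑5‑pentyloxolan‑2‑yl]dec‑9‑en‑1‑yl hexadecanoate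
Product: 19 (1R)‑1‑[(2R,4S,5S)‑4‑hydroxy‑5‑pentyloxolan‑2‑yl]dec‑9‑en‑1‑yl hexadecanoate (CNP0115574.1)
Conditions: ZnBr2, n‑PrSH, CH2Cl2, 0 °C → rt
Reagents that add atoms: none
Why: Lewis acid‑assisted acetal cleavage, in which ZnBr2 activates the MOM acetal and the thiol captures the methoxymethyl cation, should leave the ester, the oxolane and the terminal alkene intact and affects no stereocentre.

**Compound list**

1 | prop‑2‑en‑1‑ol (allyl alcohol) | C=CCO | starting material
2 | chloromethyl methyl ether | COCCl | starting material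
3 | 3‑(methoxymethoxy)prop‑1‑ene | C=CCOCOC | intermediate
4 | (+)‑B‑methoxydiisopinocampheylborane, (+)‑Ipc2BOMe | COB([C@H]1C[C@H]2C[C@H](C2(C)C)[C@@H]1C)[C@H]1C[C@H]2C[C@H](C2(C)C)[C@@H]1C | starting material
5 | hexanal | CCCCCC=O | starting material
6 | [(Z)‑3‑(methoxymethoxy)prop‑2‑en‑1‑yl]diisopinocampheylborane | COCO/C=C\CB([C@H]1C[C@H]2C[C@H](C2(C)C)[C@@H]1C)[C@H]1C[C@H]2C[C@H](C2(C)C)[C@@H]1C | intermediate
7 | diisopinocampheylborinate of 8 (O‑boron derivative of the homoallylic alcohol) | C=C[C@H](OCOC)[C@@H](OB([C@H]1C[C@H]2C[C@H](C2(C)C)[C@@H]1C)[C@H]1C[C@H]2C[C@H](C2(C)C)[C@@H]1C)CCCCC | intermediate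
8 | (3S,4S)‑3‑(methoxymethoxy)non‑1‑en‑4‑ol | C=C[C@H](OCOC)[C@@H](O)CCCCC | intermediate
9 | (4S,5S)‑5‑hydroxy‑4‑(methoxymethoxy)decanal | O=CCC[C@H](OCOC)[C@@H](O)CCCCC | intermediate
10 | (5S,6S)‑5‑(methoxymethoxy)‑6‑pentyloxan‑2‑ol (both anomers) | OC1CC[C@H](OCOC)[C@H](CCCCC)O1 | intermediate
11 | (5S,6S)‑5‑(methoxymethoxy)‑6‑pentyloxan‑2‑yl methanesulfonate | CS(=O)(=O)OC1CC[C@H](OCOC)[C@H](CCCCC)O1 | intermediate
12 | (2S,3S)‑3‑(methoxymethoxy)‑2‑pentyl‑3,4‑dihydro‑2H‑pyran | C1=CO[C@@H](CCCCC)[C@@H](OCOC)C1 | intermediate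
13 | [(3S,5S,6S)‑2‑hydroxy‑5‑(methoxymethoxy)‑6‑pentyloxan‑3‑yl]thallium(III) dinitrate (Tl trans to pentyl and MOM‑oxy) | OC1O[C@@H](CCCCC)[C@@H](OCOC)C[C@@H]1[Tl](O[N+](=O)[O-])O[N+](=O)[O-] | intermediate
14 | (2R,4S,5S)‑4‑(methoxymethoxy)‑5‑pentyloxolane‑2‑carbaldehyde | O=C[C@H]1C[C@H](OCOC)[C@H](CCCCC)O1 | intermediate
15 | 9‑bromonon‑1‑ene | C=CCCCCCCCBr | starting material
16 | (1R)‑1‑[(2R,4S,5S)‑4‑(methoxymethoxy)‑5‑pentyloxolan‑2‑yl]dec‑9‑en‑1‑ol | C=CCCCCCCC[C@@H](O)[C@H]1C[C@H](OCOC)[C@H](CCCCC)O1 | intermediate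
17 | hexadecanoyl chloride (palmitoyl chloride) | CCCCCCCCCCCCCCCC(=O)Cl | starting material
18 | (1R)‑1‑[(2R,4S,5S)‑4‑(methoxymethoxy)‑5‑pentyloxolan‑2‑yl]dec‑9‑en‑1‑yl hexadecanoate | C=CCCCCCCC[C@@H](OC(=O)CCCCCCCCCCCCCCC)[C@H]1C[C@H](OCOC)[C@H](CCCCC)O1 | intermediate
19 | (1R)‑1‑[(2R,4S,5S)‑4‑hydroxy‑5‑pentyloxolan‑2‑yl]dec‑9‑en‑1‑yl hexadecanoate | C=CCCCCCCC[C@@H](OC(=O)CCCCCCCCCCCCCCC)[C@H]1C[C@H](O)[C@H](CCCCC)O1 | target

**Step count and risks**

Total step count: 8. Longest linear sequence: 8 steps (1 → 3 → 8 → 10 → 12 → 14 → 16 → 18 → 19).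

Steps most likely to fail:

Step 5. The facial selectivity of the oxythallation may be eroded, for example by delivery of thallium to the substituted face through coordination to the MOM oxygens, and the organothallium may be solvolysed without migration of the ring oxygen. The fallback sets out from 12 and comes back at 14; it separates the face‑selective oxidation from the rearrangement and still contracts the oxane. Epoxidation of 12 with dimethyldioxirane (acetone/CH2Cl2, 0 °C) on the face away from the two substituents should give the 1,2‑anhydro epoxide F1. Methanol added to the same flask opens it at the acetal carbon with inversion to give the methyl glycoside F2, whose free hydroxyl is equatorial and trans to the pentyl group; a minor face isomer could be removed here. Triflation (Tf2O, 2,6‑lutidine, CH2Cl2, −20 °C) gives the triflate F3. Warming F3 in methanol with 2,6‑lutidine, the ring contraction of a pyranoside 2‑O‑triflate, should give the dimethyl acetal F4. Mild acetal hydrolysis (LiBF4, wet MeCN) returns 14.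

Step 6. Chelation control may be incomplete, so that Felkin–Anh addition competes and the threo selectivity falls. The fallback sets out from 14 and comes back at 18, skipping step 7. The mixture of C1′ epimers from the addition is oxidised with Dess–Martin periodinane to the ketone F5. Chelation‑controlled reduction with Zn(BH4)2 (Et2O, −20 °C) should give the erythro (1S) alcohol F6. Mitsunobu esterification of F6 with palmitic acid (PPh3, DIAD, toluene) installs the ester with inversion and gives 18.

Step 4. The anomeric mesylate may be intercepted as the chloride or hydrolysed back to the lactol instead of eliminating, and the enol ether may be lost by acid‑catalysed hydration during isolation. The fallback sets out from 8 and comes back at 12, replacing steps 3 and 4. O‑Allylation of 8 (NaH, allyl bromide, THF) gives the allyl ether F7. Ring‑closing metathesis (Grubbs second‑generation catalyst, CH2Cl2) gives the 3,6‑dihydro‑2H‑pyran F8. Ruthenium hydride‑catalysed double‑bond migration (RuHCl(CO)(PPh3)3, toluene, 80 °C) towards the ring oxygen, at the unhindered O–CH2 side, should give 12.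

**Further compounds**

F1 | step 5 | 1,2‑anhydro epoxide of 12: 2,7‑dioxabicyclo[4.1.0]heptane carrying 3‑pentyl and 4‑(methoxymethoxy), epoxide oxygen trans to both | [C@@H]12O[C@@H](CCCCC)[C@@H](OCOC)C[C@@H]1O2
F2 | step 5 | methyl glycoside: 2‑methoxy‑5‑(methoxymethoxy)‑6‑pentyloxan‑3‑ol, 2‑OMe and 3‑OH trans, 3‑OH trans to pentyl | CO[C@H]1O[C@@H](CCCCC)[C@@H](OCOC)C[C@@H]1O
F3 | step 5 | trifluoromethanesulfonate of F2 | CO[C@H]1O[C@@H](CCCCC)[C@@H](OCOC)C[C@@H]1OS(=O)(=O)C(F)(F)F
F4 | step 5 | (2S,3S,5R)‑5‑(dimethoxymethyl)‑3‑(methoxymethoxy)‑2‑pentyloxolane (dimethyl acetal of 14) | COC(OC)[C@H]1C[C@H](OCOC)[C@H](CCCCC)O1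
F5 | step 6 | 1‑[(2R,4S,5S)‑4‑(methoxymethoxy)‑5‑pentyloxolan‑2‑yl]dec‑9‑en‑1‑one | C=CCCCCCCCC(=O)[C@H]1C[C@H](OCOC)[C@H](CCCCC)O1
F6 | step 6 | (1S)‑1‑[(2R,4S,5S)‑4‑(methoxymethoxy)‑5‑pentyloxolan‑2‑yl]dec‑9‑en‑1‑ol (erythro epimer of 16) | C=CCCCCCCC[C@H](O)[C@H]1C[C@H](OCOC)[C@H](CCCCC)O1
F7 | step 4 | (3S,4S)‑3‑(methoxymethoxy)‑4‑(prop‑2‑en‑1‑yloxy)non‑1‑ene | C=C[C@H](OCOC)[C@@H](OCC=C)CCCCC
F8 | step 4 | (2S,3S)‑3‑(methoxymethoxy)‑2‑pentyl‑3,6‑dihydro‑2H‑pyran | C1C=C[C@H](OCOC)[C@H](CCCCC)O1
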